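**Retrosyn­thetic overview**
1. The target is 2,5-dihydroxy-3-hexadecyl-1,4-benzoquinone: one six-membered carbocycle, no stereocentre, numbered C1(=O), C2(OH), C3(C16H33), C4(=O), C5(OH), C6(H). The plan rests on the run C1–C2–C3–C4, four ring carbons that carry three oxygens and the chain and so map onto a squarate ring. Next to it, C5(O)=C6(H) is an oxygenated vinyl unit.
2. Both hydroxyls are unmasked last, from a methoxy group (C2) and an ethoxy group (C5), by vinylogous ester hydrolysis. The quinone comes from its hydroquinone by mild oxidation.
3. Key disconnection: C4–C5, taken back by retro-6π/retro-4π (Moore rearrangement) to a 4-[(Z)-2-ethoxyvinyl]-4-hydroxycyclobutenone. The four-membered ring is bought, and the six-membered ring is made from it in this single step.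
4. C6–C1 comes from 1,2-addition of (Z)-2-ethoxyvinyllithium to the ketone-like carbonyl of 3-hexadecyl-4-methoxycyclobutenedione. The C3–chain bond comes from hexadecylmagnesium bromide and dimethyl squarate.
5. A proton shift among the oxygens gives the degenerate tautomer (mirror through the C3···C6 axis). In that tautomer's numbering the same squarate piece reads C2–C3–C4–C5, the vinyl unit C6–C1 and the ring-closing bond C1–C2.

Key step: step 4

Remark: every chiral intermediate is a racemate and its SMILES shows one enantiomer only; the target is handled as the 1,4-quinone tautomer drawn in its SMILES.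

Step 1
Reactants: 1 1-bromohexadecane; 2 dimethyl squarate (3,4-dimethoxycyclobut-3-ene-1,2-dione)
Product: 5 4-hexadecyl-4-hydroxy-2,3-dimethoxycyclobut-2-en-1-one (racemic), via hexadecylmagnesium bromide 3 (not isolated), via bromomagnesium alkoxide 4 (not isolated)
Conditions: 1, Mg, cat. iodine, THF, 45 °C; warm solution of 3 added to 2, THF, −78 → −30 °C; sat. aq NH4Cl
Reagents that add atoms: magnesium, [Mg] (kept only in 3 and 4, gone in 5)
Why: Grignard formation is the clean way to metalate a primary alkyl bromide, and 1,2-addition to one of the two equivalent squarate carbonyls should stop after one addition because alkoxide 4 keeps only a deactivated vinylogous ester carbonyl, the new carbinol centre arising as a racemate that is lost again in step 2.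

Step 2
Reactants: 5 4-hexadecyl-4-hydroxy-2,3-dimethoxycyclobut-2-en-1-one
Product: 7 3-hexadecyl-4-methoxycyclobut-3-ene-1,2-dione, via hemiketal 6 (not isolated)
Conditions: 12 M HCl (a few drops), CH2Cl2, rt
Reagents that add atoms: water, O (oxygen of the new carbonyl; the carbinol oxygen of 5 leaves as water)
Why: In this acid-catalysed allylic transposition with hemiketal collapse (the standard conversion of squarate adducts into cyclobutenediones) the tertiary hydroxyl leaves, the allyl cation is stabilised at its far end by a methoxy group, water adds there to give the transient racemic 6, and loss of methanol unmasks the second carbonyl.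

Step 3
Reactants: 7 3-hexadecyl-4-methoxycyclobut-3-ene-1,2-dione; 8 (Z)-1-bromo-2-ethoxyethene
Product: 11 4-[(Z)-2-ethoxyvinyl]-2-hexadecyl-4-hydroxy-3-methoxycyclobut-2-en-1-one (racemic), via (Z)-2-ethoxyvinyllithium 9 (not isolated), via lithium alkoxide 10 (not isolated)
Conditions: 8, n-BuLi, Et2O, −78 °C; cold 9 cannulated into 7, THF (dilute), −78 °C; sat. aq NaHCO3, −78 → 0 °C; dried over K2CO3, Et3N-washed SiO2 or used crude
Reagents that add atoms: n-butyllithium, [Li]CCCC (lithium kept only in 9 and 10, gone in 11)
Why: Bromine–lithium exchange with retention gives the configurationally stable cis reagent 9, in which lithium and ethoxy cannot reach the anti arrangement needed for fast β-elimination, and its 1,2-addition should pick the ketone-like carbonyl next to the methoxy-bearing carbon because the other carbonyl is deactivated as a vinylogous ester, the carbinol centre forming as a racemate that step 4 erases.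

Step 4
Reactants: 11 4-[(Z)-2-ethoxyvinyl]-2-hexadecyl-4-hydroxy-3-methoxycyclobut-2-en-1-one
Product: 14 5-ethoxy-3-hexadecyl-2-methoxybenzene-1,4-diol, via dienylketene 12 (not isolated), via cyclohexadienone 13 (not isolated)
Conditions: degassed toluene (0.02 M), 110 °C, Ar, base-washed glassware
Reagents that add atoms: none
Why: Heat breaks the C(=O)–C(OH) bond of the four-membered ring in a conrotatory 4π electrocyclic opening in which the donor hydroxyl turns outward (torquoselectivity), so the ethoxyvinyl arm turns inward and ends cis to the ketene in 12. The sp ketene carbon of 12 then bonds to the ethoxy-bearing vinyl terminus in a thermal disrotatory 6π electrocyclisation that closes the only six-membered carbocycle (target bond C4–C5) and gives dienone 13, whose enolisation to the arene 14 makes the sequence irreversible. The closest known reaction type is this very one, the Moore rearrangement of squarate-derived 4-alkenyl-4-hydroxycyclobutenones to hydroquinones. No lasting stereocentre is made: the carbinol centre of 11 vanishes on opening, the sp3 centre of 13 vanishes on tautomerisation, and the Z geometry of the enol ether is erased, its only cost being an inward ethoxy group that should slow but not stop closure onto the unhindered ketene carbon. The step needs rotational selectivity, secured by the hydroxyl on the breaking bond, and positional fidelity, secured because in 11 the chain already sits next to the future ketene carbon and the methoxy group next to the carbinol carbon, so the oxygens can only end 1,2,4,5 with the chain between C2 and C4. Dilute, oxygen-free and strictly acid-free conditions should keep the ketene from intermolecular trapping and the β-ethoxyvinyl carbinol from ionising.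

Step 5
Reactants: 14 5-ethoxy-3-hexadecyl-2-methoxybenzene-1,4-diol
Product: 15 5-ethoxy-3-hexadecyl-2-methoxycyclohexa-2,5-diene-1,4-dione
Conditions: Ag2O, K2CO3, Et2O, rt, dark
Reagents that add atoms: none
Why: Ag2O is a mild, neutral two-electron oxidant for the hydroquinone to p-benzoquinone oxidation, and the very electron-rich 14 should react at room temperature without harm to the alkoxy groups or the chain.

Step 6
Reactants: 15 5-ethoxy-3-hexadecyl-2-methoxycyclohexa-2,5-diene-1,4-dione
Product: 17 2,5-dihydroxy-3-hexadecylcyclohexa-2,5-diene-1,4-dione (target), via disodium salt 16 (not isolated)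
Conditions: 2 M aq NaOH, EtOH/THF, 70 °C, N2; then 2 M HCl, 0 °C, pH 1
Reagents that add atoms: sodium hydroxide, [Na+].[OH-] (both new hydroxyl oxygens of 17; sodium kept only in 16)
Why: Each alkoxy-bearing carbon is the β-carbon of a vinylogous ester, so hydroxide should displace methoxide and ethoxide by conjugate addition–elimination (vinylogous saponification, well known for 2,5-dialkoxyquinones), the dianion 16 resists further attack, and acid releases the target.

**Compound list**
1 | 1-bromohexadecane | CCCCCCCCCCCCCCCCBr | starting material
2 | dimethyl squarate (3,4-dimethoxycyclobut-3-ene-1,2-dione) | COC1=C(OC)C(=O)C1=O | starting material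
3 | hexadecylmagnesium bromide | CCCCCCCCCCCCCCCC[Mg]Br | intermediate
4 | bromomagnesium alkoxide of 5 (racemic) | CCCCCCCCCCCCCCCC[C@]1(O[Mg]Br)C(OC)=C(OC)C1=O | intermediate
5 | 4-hexadecyl-4-hydroxy-2,3-dimethoxycyclobut-2-en-1-one (racemic) | CCCCCCCCCCCCCCCC[C@]1(O)C(OC)=C(OC)C1=O | intermediate
6 | 2-hexadecyl-4-hydroxy-3,4-dimethoxycyclobut-2-en-1-one, hemiketal (racemic) | CCCCCCCCCCCCCCCCC1=C(OC)[C@](O)(OC)C1=O | intermediate
7 | 3-hexadecyl-4-methoxycyclobut-3-ene-1,2-dione | CCCCCCCCCCCCCCCCC1=C(OC)C(=O)C1=O | intermediate
8 | (Z)-1-bromo-2-ethoxyethene | CCO/C=C\Br | starting material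
9 | (Z)-2-ethoxyvinyllithium | CCO/C=C\[Li] | intermediate
10 | lithium alkoxide of 11 (racemic) | CCCCCCCCCCCCCCCCC1=C(OC)[C@@](O[Li])(/C=C\OCC)C1=O | intermediate
11 | 4-[(Z)-2-ethoxyvinyl]-2-hexadecyl-4-hydroxy-3-methoxycyclobut-2-en-1-one (racemic) | CCCCCCCCCCCCCCCCC1=C(OC)[C@@](O)(/C=C\OCC)C1=O | intermediate
12 | (3Z,5Z)-6-ethoxy-2-hexadecyl-4-hydroxy-3-methoxyhexa-1,3,5-trien-1-one, dienylketene | CCCCCCCCCCCCCCCCC(=C=O)/C(OC)=C(O)\C=C/OCC | intermediate
13 | 6-ethoxy-2-hexadecyl-4-hydroxy-3-methoxycyclohexa-2,4-dien-1-one (racemic) | CCCCCCCCCCCCCCCCC1=C(OC)C(O)=C[C@H](OCC)C1=O | intermediate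
14 | 5-ethoxy-3-hexadecyl-2-methoxybenzene-1,4-diol | CCCCCCCCCCCCCCCCc1c(OC)c(O)cc(OCC)c1O | intermediate
15 | 5-ethoxy-3-hexadecyl-2-methoxycyclohexa-2,5-diene-1,4-dione | CCCCCCCCCCCCCCCCC1=C(OC)C(=O)C=C(OCC)C1=O | intermediate
16 | disodium salt of 17 | CCCCCCCCCCCCCCCCC1=C([O-])C(=O)C=C([O-])C1=O.[Na+].[Na+] | intermediate
17 | 2,5-dihydroxy-3-hexadecylcyclohexa-2,5-diene-1,4-dione | CCCCCCCCCCCCCCCCC1=C(O)C(=O)C=C(O)C1=O | target

Total step count: 6. Longest linear sequence: 6 (from 1 or 2 to 17).

**Steps most likely to fail**

Step 4.
- Risk: the inward ethoxy group may slow the 6π closure enough for intermolecular ketene trapping to compete.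
- Risk: traces of acid may ionise the tertiary allylic carbinol before the ring opens.
- Risk: a share of inward hydroxyl rotation would divert material to lactonisation.
- Fallback: it leaves the squarate logic, sets out from 1 and comes back to the route at 16. Purchased 1,2,4,5-tetramethoxybenzene (COc1cc(OC)c(OC)cc1OC) would be lithiated between two methoxy groups with n-BuLi in THF (directed ortho-metalation) to 2,3,5,6-tetramethoxyphenyllithium F1. Alkylation with 1 in the presence of DMPU should give 3-hexadecyl-1,2,4,5-tetramethoxybenzene F2. Oxidative demethylation with (NH4)2Ce(NO3)6 in MeCN/H2O should give 3-hexadecyl-2,5-dimethoxycyclohexa-2,5-diene-1,4-dione F3. The NaOH conditions of step 6 should then turn F3 into 16.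

Step 3.
- Risk: local warming may cause dehydrobromination of 8 or decay of the vinyllithium.
- Risk: the waxy dione may precipitate at −78 °C, so that addition becomes incomplete or less selective between the two carbonyls.
- Risk: deprotonation may occur at the chain CH2 next to the ring.
- Risk: acid-induced loss of the enol ether may occur on work-up or on silica.
- Fallback: it sets out from 7 and comes back at 11. Purchased ethoxyacetylene (CCOC#C) and n-BuLi in THF at −78 °C would give lithium ethoxyacetylide F4, a reagent with no β-elimination pathway. Addition to the same ketone-like carbonyl of 7 should give the lithium alkoxide F5. A NaHCO3 quench should then give 4-(ethoxyethynyl)-2-hexadecyl-4-hydroxy-3-methoxycyclobut-2-en-1-one F6. Syn semihydrogenation (H2, Pd on CaCO3 poisoned with Pb(OAc)2, quinoline, EtOAc) should deliver the Z enol ether 11. The tetrasubstituted ring alkene should be left alone.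

Step 6.
- Risk: the reaction may stall after the first substitution, because the second must occur on an anionic vinylogous carboxylate flanked by the chain.
- Risk: the amphiphilic salt may aggregate like a soap.
- Risk: the electron-rich dianion may degrade oxidatively if air enters.
- Fallback: it sets out from 14, bypasses steps 5 and 6 and comes back at 17. BBr3 in CH2Cl2 (−78 °C → rt) would cleave both alkyl aryl ethers at the arene oxidation level. Aqueous work-up should give 3-hexadecylbenzene-1,2,4,5-tetrol F7. Stirring F7 in EtOAc under air should oxidise it to the dihydroxyquinone 17.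

**Further compounds**
F1 | step 4 | 2,3,5,6-tetramethoxyphenyllithium | COc1cc(OC)c(OC)c([Li])c1OC
F2 | step 4 | 3-hexadecyl-1,2,4,5-tetramethoxybenzene | CCCCCCCCCCCCCCCCc1c(OC)c(OC)cc(OC)c1OC
F3 | step 4 | 3-hexadecyl-2,5-dimethoxycyclohexa-2,5-diene-1,4-dione | CCCCCCCCCCCCCCCCC1=C(OC)C(=O)C=C(OC)C1=O
F4 | step 3 | lithium ethoxyacetylide | CCOC#C[Li]
F5 | step 3 | lithium alkoxide of F6 (racemic) | CCCCCCCCCCCCCCCCC1=C(OC)[C@@](O[Li])(C#COCC)C1=O
F6 | step 3 | 4-(ethoxyethynyl)-2-hexadecyl-4-hydroxy-3-methoxycyclobut-2-en-1-one (racemic) | CCCCCCCCCCCCCCCCC1=C(OC)[C@@](O)(C#COCC)C1=O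
F7 | step 6 | 3-hexadecylbenzene-1,2,4,5-tetrol | CCCCCCCCCCCCCCCCc1c(O)c(O)cc(O)c1O
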